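Ring A of the drimane core is disconnected at C1–C2 and C3–C4, leaving a two-carbon unit (C2–C3) and a ring B derived from (R)-carvone that carries an isopropenyl group on C5 and a formyl group on quaternary C10. The key step exploits the gem-dimethyl carbon C4 and the unfunctionalised C1–C3 methylenes: hydrogen-atom transfer turns the isopropenyl group into a tertiary C4 radical that adds to vinyltriphenylphosphonium bromide, and the derived ylide closes onto the C1 aldehyde by Wittig reaction, so trans-fused ring A forms in one operation. Hydrogenation, C9 methylenation, hydroboration/Suzuki coupling with the bromoarene and MOM removal complete the route.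

Key step: step 4

Remark: drimane numbering (ring A: C1–C5, C10; ring B: C5–C10; benzylic carbon C11) is used for the terpenoid carbons of all intermediates, so C5, C10, C9 and C4 correspond to C5, C6, C1 and the internal isopropenyl carbon of carvone. α/β refer to the usual drimane orientation (10-CH3 β). (R)-(−)-Carvone, vinyltriphenylphosphonium bromide and benzene-1,2,4-triol are taken as commercial.

Step 1
Reactants: 1 (R)-(−)-carvone
Product: 3 (5R)-2,6-dimethyl-5-(prop-1-en-2-yl)cyclohex-2-en-1-one (6-methylcarvone; both C6 epimers), via lithium dienolate 2 (not isolated)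
Conditions: LiN(i-Pr)2, THF, −78 °C; MeI, −78 to 0 °C
Reagents that add atoms: iodomethane, CI
Why: Kinetic α'-deprotonation of the enone gives the cross-conjugated lithium dienolate, which is C-methylated (enolate alkylation); the configuration of the new centre is immaterial because it is erased on enolisation in step 2.

Step 2
Reactants: 3 6-methylcarvone
Product: 5 (5S,6R)-6-(hydroxymethyl)-2,6-dimethyl-5-(prop-1-en-2-yl)cyclohex-2-en-1-one, via lithium enolate 4 (not isolated)
Conditions: LiN(i-Pr)2, THF, −78 °C; CH2O (gas, from paraformaldehyde), −78 °C; AcOH quench at −78 °C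
Reagents that add atoms: formaldehyde, C=O
Why: Aldol addition of the tetrasubstituted lithium enolate to monomeric formaldehyde should occur on the face anti to the adjacent C5 isopropenyl group, which sets quaternary C10 with the methyl group cis and the hydroxymethyl group trans to the isopropenyl group (substrate-controlled enolate hydroxymethylation).

Step 3
Reactants: 5 hydroxymethyl ketone
Product: 6 (1R,6S)-1,3-dimethyl-2-oxo-6-(prop-1-en-2-yl)cyclohex-3-ene-1-carbaldehyde
Conditions: Dess–Martin periodinane, CH2Cl2, 0 °C to rt
Reagents that add atoms: none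
Why: Dess–Martin oxidation of the neopentyl primary alcohol under neutral conditions should give the non-enolisable β-keto aldehyde without retro-aldol cleavage or deformylation.

Step 4
Reactants: 6 keto aldehyde; 7 vinyltriphenylphosphonium bromide
Product: 10 (4aS,8aS)-2,5,5,8a-tetramethyl-4a,5,6,8a-tetrahydronaphthalen-1(4H)-one (11-nordrima-1,7-dien-9-one; 5α-H and 10β-CH3), via phosphonium salt 8 (not isolated), via ylide 9 (not isolated)
Conditions: Fe(acac)3 (0.3 equiv), PhSiH3 (1.5 equiv), 7 (1.3 equiv), EtOH/CH2Cl2, rt; volatiles removed; KN(SiMe3)2, THF, −78 °C to rt, same flask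
Reagents that add atoms: none
Why: Proposed new method: an iron hydride formed from Fe(acac)3 and PhSiH3 transfers a hydrogen atom to the terminal CH2 of the isopropenyl group, and the tertiary C4 radical adds to the CH2 terminus of the cationic acceptor 7 (C3–C4 bond); reduction of the α-phosphonio radical by divalent iron and protonation by ethanol give salt 8, which the amide base returns to ylide 9 for an intramolecular Wittig reaction with the C1 aldehyde (C1–C2 bond, loss of Ph3PO). The closest known reaction types are the metal-hydride HAT radical conjugate addition/aldol annulation of alkenyl aldehydes with unsaturated carbonyl acceptors, the photoredox radical addition to vinylphosphonium salts followed by Wittig olefination, and the Schweizer annulation. Ring A closes as a six-membered ring by 6-exo-trig attack of the ylide carbon C2 on the aldehyde carbon, a formal [4+2] union of C1–C10–C5–C4 with C2–C3. No stereocentre is created; the trans ring fusion follows from the trans relation of the C5 side chain and the C10 formyl group fixed in steps 1 and 2, both equatorial in the reactive conformer. The step needs hydrogen-atom transfer to the electron-rich 1,1-disubstituted alkene and not to the electron-poor enone, capture of the nucleophilic radical by the acceptor used in excess, and Wittig reaction at the aldehyde and not at the C9 ketone; the last is secured because closure onto C9 would give a bridgehead alkene in a bicyclo[3.3.1]nonane.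

Step 5
Reactants: 10 dienone
Product: 11 (4aS,8aS)-2,5,5,8a-tetramethyl-4a,5,6,7,8,8a-hexahydronaphthalen-1(4H)-one (11-nordrim-7-en-9-one)
Conditions: H2 (1 atm), RhCl(PPh3)3 (5 mol %), benzene, rt
Reagents that add atoms: none
Why: Homogeneous hydrogenation with RhCl(PPh3)3 should reduce the cis-disubstituted C1=C2 alkene and leave the trisubstituted, conjugated C7=C8 alkene untouched (chemoselective alkene hydrogenation).

Step 6
Reactants: 11 enone
Product: 12 (4aS,8aS)-3,4a,8,8-tetramethyl-4-methylidene-1,4,4a,5,6,7,8,8a-octahydronaphthalene (drima-7,9(11)-diene)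
Conditions: Ph3PCH3Br, KOt-Bu, toluene, 90 °C
Reagents that add atoms: methyltriphenylphosphonium bromide, C[P+](c1ccccc1)(c1ccccc1)c1ccccc1.[Br-]
Why: Wittig methylenation of the hindered conjugated C9 ketone with methylenetriphenylphosphorane at elevated temperature should give the exocyclic 1,3-diene without touching a stereocentre.

Step 7
Reactants: 13 benzene-1,2,4-triol
Product: 14 1,2,4-tris(methoxymethoxy)benzene
Conditions: MOMCl, i-Pr2NEt, CH2Cl2, 0 °C to rt, under argon
Reagents that add atoms: chloromethyl methyl ether, COCCl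
Why: O-Alkylation of the three phenols gives MOM ethers that direct the lithiation of step 8 and can be removed later by mild acid (acetal protection).

Step 8
Reactants: 14 tris-MOM ether
Product: 16 2,3,6-tris(methoxymethoxy)benzaldehyde, via aryllithium 15 (not isolated)
Conditions: n-BuLi, TMEDA, THF, 0 °C; DMF, 0 °C to rt; H2O
Reagents that add atoms: N,N-dimethylformamide, CN(C)C=O
Why: Directed ortho-metalation should occur at the ring position flanked by two OMOM groups, and the aryllithium is formylated by DMF.

Step 9
Reactants: 16 aldehyde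
Product: 17 3-bromo-2,5,6-tris(methoxymethoxy)benzaldehyde
Conditions: NBS, MeCN, 0 °C to rt
Reagents that add atoms: N-bromosuccinimide, O=C1CCC(=O)N1Br
Why: Electrophilic aromatic bromination should take the free position that is ortho to one OMOM group, para to another and meta to the formyl group, the other free position being para to the formyl group and deactivated.

Step 10
Reactants: 12 drima-7,9(11)-diene; 17 aryl bromide
Product: 19 2,3,6-tris(methoxymethoxy)-5-{[(1S,4aS,8aS)-2,5,5,8a-tetramethyl-1,4,4a,5,6,7,8,8a-octahydronaphthalen-1-yl]methyl}benzaldehyde, via alkylborane 18 (not isolated)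
Conditions: 9-BBN (1.2 equiv), THF, 0 °C to rt; then 17, Pd(dppf)Cl2 (10 mol %), K3PO4 (aq), DMF, 60 °C
Reagents that add atoms: none
Why: Hydroboration of the 1,1-disubstituted terminus of the diene with 9-BBN places boron on C11 and delivers hydrogen to C9 from the α face, anti to the axial C10 methyl group, which sets 9S with C11 equatorial, and the primary alkylborane then undergoes B-alkyl Suzuki–Miyaura coupling with the aryl bromide.

Step 11
Reactants: 19 tris-MOM ether of the target
Product: 20 2,3,6-trihydroxy-5-{[(1S,4aS,8aS)-2,5,5,8a-tetramethyl-1,4,4a,5,6,7,8,8a-octahydronaphthalen-1-yl]methyl}benzaldehyde (CNP0114581.2)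
Conditions: HCl (aq, 2 M), MeOH/THF, 40 °C, degassed
Reagents that add atoms: none
Why: Acid-catalysed transacetalisation in methanol should remove the three MOM groups under conditions mild enough to avoid protonation of the C7=C8 alkene and cyclisation of the ortho phenol onto C8.

Compound list
1 | (R)-(−)-carvone, (5R)-2-methyl-5-(prop-1-en-2-yl)cyclohex-2-en-1-one | CC1=CC[C@@H](C(C)=C)CC1=O | starting material
2 | lithium dienolate of 1 (O–Li on C9, C9=C10 and C7=C8) | CC1=CC[C@@H](C(C)=C)C=C1O[Li] | intermediate
3 | (5R)-2,6-dimethyl-5-(prop-1-en-2-yl)cyclohex-2-en-1-one (6-methylcarvone, C6 epimer mixture, C6 left undefined) | CC1=CC[C@@H](C(C)=C)C(C)C1=O | intermediate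
4 | lithium enolate of 3 (O–Li on C9, tetrasubstituted C9=C10) | CC1=CC[C@@H](C(C)=C)C(C)=C1O[Li] | intermediate
5 | (5S,6R)-6-(hydroxymethyl)-2,6-dimethyl-5-(prop-1-en-2-yl)cyclohex-2-en-1-one (CH3 cis, CH2OH trans to isopropenyl) | CC1=CC[C@@H](C(C)=C)[C@](C)(CO)C1=O | intermediate
6 | (1R,6S)-1,3-dimethyl-2-oxo-6-(prop-1-en-2-yl)cyclohex-3-ene-1-carbaldehyde (CHO trans to isopropenyl) | CC1=CC[C@@H](C(C)=C)[C@](C)(C=O)C1=O | intermediate
7 | vinyltriphenylphosphonium bromide | C=C[P+](c1ccccc1)(c1ccccc1)c1ccccc1.[Br-] | starting material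
8 | {3-[(1S,2R)-2-formyl-2,4-dimethyl-3-oxocyclohex-4-en-1-yl]-3-methylbutyl}triphenylphosphonium bromide | CC1=CC[C@@H](C(C)(C)CC[P+](c2ccccc2)(c2ccccc2)c2ccccc2)[C@](C)(C=O)C1=O.[Br-] | intermediate
9 | {3-[(1S,2R)-2-formyl-2,4-dimethyl-3-oxocyclohex-4-en-1-yl]-3-methylbutylidene}triphenylphosphorane | CC1=CC[C@@H](C(C)(C)CC=P(c2ccccc2)(c2ccccc2)c2ccccc2)[C@](C)(C=O)C1=O | intermediate
10 | (4aS,8aS)-2,5,5,8a-tetramethyl-4a,5,6,8a-tetrahydronaphthalen-1(4H)-one (trans-fused, C1=C2 and C7=C8) | CC1=CC[C@H]2C(C)(C)CC=C[C@]2(C)C1=O | intermediate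
11 | (4aS,8aS)-2,5,5,8a-tetramethyl-4a,5,6,7,8,8a-hexahydronaphthalen-1(4H)-one (11-nordrim-7-en-9-one) | CC1=CC[C@H]2C(C)(C)CCC[C@]2(C)C1=O | intermediate
12 | (4aS,8aS)-3,4a,8,8-tetramethyl-4-methylidene-1,4,4a,5,6,7,8,8a-octahydronaphthalene (drima-7,9(11)-diene) | CC1=CC[C@H]2C(C)(C)CCC[C@]2(C)C1=C | intermediate
13 | benzene-1,2,4-triol | Oc1ccc(O)c(O)c1 | starting material
14 | 1,2,4-tris(methoxymethoxy)benzene | COCOc1ccc(OCOC)c(OCOC)c1 | intermediate
15 | [2,3,6-tris(methoxymethoxy)phenyl]lithium | COCOc1ccc(OCOC)c(OCOC)c1[Li] | intermediate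
16 | 2,3,6-tris(methoxymethoxy)benzaldehyde | COCOc1ccc(OCOC)c(OCOC)c1C=O | intermediate
17 | 3-bromo-2,5,6-tris(methoxymethoxy)benzaldehyde | COCOc1c(Br)cc(OCOC)c(OCOC)c1C=O | intermediate
18 | B-(drim-7-en-11-yl)-9-borabicyclo[3.3.1]nonane (5α-H, 9α-H, 10β-CH3) | CC1=CC[C@H]2C(C)(C)CCC[C@]2(C)[C@H]1CB1C2CCCC1CCC2 | intermediate
19 | 2,3,6-tris(methoxymethoxy)-5-{[(1S,4aS,8aS)-2,5,5,8a-tetramethyl-1,4,4a,5,6,7,8,8a-octahydronaphthalen-1-yl]methyl}benzaldehyde | CC1=CC[C@H]2C(C)(C)CCC[C@]2(C)[C@H]1Cc1cc(OCOC)c(OCOC)c(C=O)c1OCOC | intermediate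
20 | 2,3,6-trihydroxy-5-{[(1S,4aS,8aS)-2,5,5,8a-tetramethyl-1,4,4a,5,6,7,8,8a-octahydronaphthalen-1-yl]methyl}benzaldehyde | CC1=CC[C@H]2C(C)(C)CCC[C@]2(C)[C@H]1Cc1cc(O)c(O)c(C=O)c1O | target

Total step count: 11. Longest linear sequence: 8 steps (steps 1–6, 10 and 11, from carvone); steps 7–9 build the arene separately.

Steps most likely to fail

Step 4 (proposed new method). The tertiary radical may be quenched by hydrogen transfer before it adds to the phosphonium acceptor, or the base may attack the β-keto aldehyde (deformylation) before the ylide closes. The fallback sets out from 6 and comes back at 10, using the known iron-hydride radical conjugate addition/aldol annulation. With acrolein, Fe(acac)3 and PhSiH3 in EtOH/ethylene glycol, 6 should give the β-hydroxy aldehyde F1 by forming the same two bonds (C3–C4 by radical addition, C1–C2 by aldol closure). Acid-catalysed dehydration (p-TsOH cat., benzene, 60 °C) should give the enal F2. Decarbonylation with stoichiometric RhCl(PPh3)3 in refluxing toluene should then give 10.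

Step 10. Hydroboration may occur on the wrong face of C9 or at C7=C8, the hindered β-branched alkylborane may transmetalate slowly and be lost by protodeboronation, or residual borane may reduce the aldehyde. The fallback sets out from 12 and comes back at 19, separating the two events. Hydroboration with 9-BBN followed by NaOH/H2O2 should give drimenol F3, whose C9 configuration can be checked and whose epimer can be removed at this stage. Iodination (I2, PPh3, imidazole) should give the iodide F4. Nickel-catalysed reductive cross-electrophile coupling of F4 with 17 (NiBr2·glyme, 4,4'-di-tert-butyl-2,2'-bipyridine, Zn, NaI, DMA) tolerates the aldehyde and should give 19.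

Step 6. Addition of the ylide to the hindered, conjugated C9 ketone may be slow and lose out to γ-deprotonation of the enone. The fallback sets out from 11 and comes back at 12 by Peterson olefination. Addition of Me3SiCH2Li in the presence of CeCl3 (THF, −78 °C) should give the β-hydroxysilane F5, and syn-elimination with KH in THF should give 12.

Further compounds
F1 | step 4 | (4aS,8aR)-1-hydroxy-4,4,7,8a-tetramethyl-8-oxo-1,2,3,4,4a,5,8,8a-octahydronaphthalene-2-carbaldehyde (C1/C2 diastereomer mixture) | CC1=CC[C@H]2C(C)(C)CC(C=O)C(O)[C@]2(C)C1=O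
F2 | step 4 | (4aS,8aS)-4,4,7,8a-tetramethyl-8-oxo-3,4,4a,5,8,8a-hexahydronaphthalene-2-carbaldehyde | CC1=CC[C@H]2C(C)(C)CC(C=O)=C[C@]2(C)C1=O
F3 | step 10 | [(1S,4aS,8aS)-2,5,5,8a-tetramethyl-1,4,4a,5,6,7,8,8a-octahydronaphthalen-1-yl]methanol (drimenol) | CC1=CC[C@H]2C(C)(C)CCC[C@]2(C)[C@H]1CO
F4 | step 10 | (1S,4aS,8aS)-1-(iodomethyl)-2,5,5,8a-tetramethyl-1,4,4a,5,6,7,8,8a-octahydronaphthalene | CC1=CC[C@H]2C(C)(C)CCC[C@]2(C)[C@H]1CI
F5 | step 6 | (4aS,8aS)-2,5,5,8a-tetramethyl-1-[(trimethylsilyl)methyl]-1,4,4a,5,6,7,8,8a-octahydronaphthalen-1-ol (C1 epimer mixture) | CC1=CC[C@H]2C(C)(C)CCC[C@]2(C)C1(O)C[Si](C)(C)C
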